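**Assumption:** natural (+)-aromadendrin [(2R,3R)-dihydrokaempferol] and tert-butyl (2-methylbut-3-en-2-yl) carbonate are treated as purchasable (the carbonate is otherwise one step from 2-methylbut-3-en-2-ol and Boc2O).

## Retrosynthetic overview

1. The target (2R,3R)-8,3'-diprenyl-dihydrokaempferol comes from its 7-O-MOM ether by acid deprotection.
2. Both C-prenyl bonds are made in one pot by [3,3] shifts of a bis-allyl ether: the 5-O-prenyl group migrates to C8 (para-Claisen–Cope) and the 4'-O-(1,1-dimethylallyl) group migrates to C3' (ortho-Claisen).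
3. The ethers are installed on (+)-aromadendrin in order of phenol acidity: 7-OH (MOM), then 4'-OH (Pd reverse prenylation), then the chelated 5-OH (Mitsunobu).
4. No ring is built. The chromanone core and both stereocentres (2R,3R) are bought in (+)-aromadendrin, and no step makes or breaks a bond at C2 or C3.

## Route

**Step 1**
Reactants: 1, (+)-aromadendrin; 2, chloromethyl methyl ether (MOMCl)
Product: 3, (2R,3R)-3,5-dihydroxy-2-(4-hydroxyphenyl)-7-(methoxymethoxy)chroman-4-one
Conditions: MOMCl (1.05 equiv), K2CO3 (1.1 equiv), acetone, 0 °C → rt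
Reagents that add atoms: MOMCl, COCCl
Why: Williamson etherification with one equivalent of weak base, which ionises only the vinylogous-acid 7-OH (pKa ≈ 7.5), leaving the 4'-OH (≈ 10), the chelated 5-OH and the 3-OH untouched; C2/C3 are not involved.

**Step 2**
Reactants: 3; 4, tert-butyl (2-methylbut-3-en-2-yl) carbonate
Product: 5, (2R,3R)-3,5-dihydroxy-7-(methoxymethoxy)-2-[4-(2-methylbut-3-en-2-yloxy)phenyl]chroman-4-one
Conditions: 4 (1.5 equiv), Pd(PPh3)4 (5 mol %), THF, 0 °C → rt, short reaction time
Reagents that add atoms: tert-butyl (2-methylbut-3-en-2-yl) carbonate, C=CC(C)(C)OC(=O)OC(C)(C)C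
Why: Decarboxylative Tsuji–Trost O-allylation, in which the only unhindered phenoxide (4'-O⁻) attacks the π-prenyl-Pd at its more substituted end under kinetic control to give the tertiary ("reverse-prenyl") ether; the chelated 5-OH and the aliphatic 3-OH do not compete.

**Step 3**
Reactants: 5; 6, prenol (3-methylbut-2-en-1-ol)
Product: 7, (2R,3R)-3-hydroxy-7-(methoxymethoxy)-5-(3-methylbut-2-enyloxy)-2-[4-(2-methylbut-3-en-2-yloxy)phenyl]chroman-4-one
Conditions: prenol (1.5 equiv), PPh3 (1.5 equiv), DIAD (1.5 equiv, slow addition), THF, 0 °C → rt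
Reagents that add atoms: prenol, CC(C)=CCO
Why: Mitsunobu etherification, in which the primary allylic alcohol is activated far faster than the hindered, H-bonded 3-OH and the only remaining phenol (5-OH) is the nucleophile; the neutral conditions avoid base-induced C-ring opening.

**Step 4 (key step)**
Reactants: 7
Product: 8, (2R,3R)-3,5-dihydroxy-2-[4-hydroxy-3-(3-methylbut-2-enyl)phenyl]-7-(methoxymethoxy)-8-(3-methylbut-2-enyl)chroman-4-one
Conditions: Eu(fod)3 (10 mol %), NaHCO3, PhCl, 85 °C, then 120 °C, one pot, Ar
Reagents that add atoms: none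
Why: Tandem sigmatropic rearrangement: Eu-chelated aromatic Claisen of the 5-O-prenyl ether to the C6 dienone, then Cope shift to C8 and enolisation (para-Claisen–Cope, giving a normal prenyl at C8); thermal ortho-Claisen of the 4'-O-(1,1-dimethylallyl) ether gives the normal prenyl at C3' (the two ortho positions are equivalent). No new stereocentre is formed.

**Step 5**
Reactants: 8
Product: 9, Lespedezaflavanone C
Conditions: 3 M aq. HCl, MeOH, 40–45 °C, stop at full conversion
Reagents that add atoms: none
Why: Acid-catalysed acetal hydrolysis of the aryl MOM ether; the conditions are mild enough to leave the o-prenylphenols uncyclised and the trans-(2R,3R) ketol unchanged.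

## Compound list

1 | (+)-aromadendrin, (2R,3R)-3,5,7-trihydroxy-2-(4-hydroxyphenyl)chroman-4-one | Oc1ccc([C@H]2Oc3cc(O)cc(O)c3C(=O)[C@@H]2O)cc1 | starting material
2 | chloromethyl methyl ether (MOMCl) | COCCl | starting material
3 | 7-O-MOM-aromadendrin | Oc1ccc([C@H]2Oc3cc(OCOC)cc(O)c3C(=O)[C@@H]2O)cc1 | intermediate
4 | tert-butyl (2-methylbut-3-en-2-yl) carbonate | C=CC(C)(C)OC(=O)OC(C)(C)C | starting material
5 | 7-O-MOM-4'-O-(1,1-dimethylallyl)aromadendrin | C=CC(C)(C)Oc1ccc([C@H]2Oc3cc(OCOC)cc(O)c3C(=O)[C@@H]2O)cc1 | intermediate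
6 | prenol (3-methylbut-2-en-1-ol) | CC(C)=CCO | starting material
7 | 7-O-MOM-5-O-prenyl-4'-O-(1,1-dimethylallyl)aromadendrin | C=CC(C)(C)Oc1ccc([C@H]2Oc3cc(OCOC)cc(OCC=C(C)C)c3C(=O)[C@@H]2O)cc1 | intermediate
8 | 7-O-MOM-8,3'-diprenylaromadendrin | CC(C)=CCc1cc([C@H]2Oc3c(CC=C(C)C)c(OCOC)cc(O)c3C(=O)[C@@H]2O)ccc1O | intermediate
9 | Lespedezaflavanone C, (2R,3R)-3,5,7-trihydroxy-2-[4-hydroxy-3-(3-methylbut-2-enyl)phenyl]-8-(3-methylbut-2-enyl)chroman-4-one | CC(C)=CCc1cc([C@H]2Oc3c(CC=C(C)C)c(O)cc(O)c3C(=O)[C@@H]2O)ccc1O | target

## Summary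

Total steps: 5. Longest linear sequence: 5 (fully linear from 1).

Three steps most likely to fail:

1. **Step 4.** The C6 dienone may enolise before the Cope shift, giving the 6-(1,1-dimethylallyl) isomer, and the B-ring ether may lose isoprene. Fallback: move the A-ring allyl donor to O7. Make the 7,4'-bis(1,1-dimethylallyl) ether of 1, acetylate 3-OH/5-OH to switch off the 5-OH···O=C chelate (which should steer the ortho-Claisen to C8 rather than C6), run a double ortho-Claisen, then deacetylate.
2. **Step 3.** The free 3-OH may be activated, or the chelated 5-OH may react sluggishly. Fallback: change the protecting-group plan by masking the 3-OH of 5 as a TES ether before the Mitsunobu; it is removed together with the MOM group in the final acid step.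
3. **Step 2.** The tertiary ether may isomerise to the linear O-prenyl ether, or C-allylation may compete. Fallback: build the tertiary ether in two steps without π-allyl chemistry, by Cu-catalysed O-propargylation with 3-chloro-3-methylbut-1-yne (CuCl2 cat., DBU, MeCN, 0 °C) followed by Lindlar semi-hydrogenation to the 1,1-dimethylallyl ether.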